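**Retrosynthetic overview**
- The target is ent-epiafzelechin-(4β→8)-epiafzelechin-(4α→8)-(2S,3S,4R)-flavan-3,4-diol. Both interflavan bonds are 3,4-cis (upper and middle units all-cis), which cation-plus-arene coupling cannot give because the arene adds trans to O3. Each C4–C8 bond is therefore made first as an aryl ketone (C8 aryllithium + Weinreb amide), and hydride is the last group to reach C4.
- Upper pyran ring (key step): the C4–C4a bond is closed by reductive Friedel–Crafts cyclisation of the ketone that sits on C8 of ring D. The enabling feature is that C4 of the upper unit is a diarylmethine between two 1,3,5-trioxygenated rings (ring A of the upper unit, ring D of the middle unit) and C4a of ring A lies ortho to O1 and O5 and para to O7. Ring A can thus attack the C4 carbonyl, and the doubly stabilised C4 cation takes hydride anti to the axial C3–O bond.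
- The same operation closes the middle pyran ring one cycle earlier. The lower pyran ring is closed last, also at C4–C4a, by hydroxyalkylation of an aldehyde without a reductant, which leaves the 4-OH (3,4-trans).
- All C2/C3 pairs come from Evans syn-glycolate aldols. Each O1–C8a aryl ether is made by Pd-catalysed O-arylation with retention at C2; 1,5-bis(benzyloxy)-2,3-dibromobenzene brings the C8 bromine of rings D and G.
- Ring order: middle C ring (step 12), upper C ring (step 14), lower C ring (step 17); then global debenzylation.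

Key step: step 14

Assumption: both enantiomers of 4-benzyl-3-[(benzyloxy)acetyl]oxazolidin-2-one and 1,3-bis(benzyloxy)-5-bromobenzene are taken as purchased, and rotation about the two C4–C8 bonds is taken as free, since the target defines no axis.

**Step 1**
Reactants: 1 (R)-4-benzyl-3-[(benzyloxy)acetyl]oxazolidin-2-one; 2 4-(benzyloxy)benzaldehyde
Product: 3 (R)-4-benzyl-3-[(2R,3S)-2-(benzyloxy)-3-[4-(benzyloxy)phenyl]-3-hydroxypropanoyl]oxazolidin-2-one
Conditions: Bu2BOTf, Et3N, CH2Cl2, −78 → 0 °C; 2, −78 → 0 °C; H2O2, pH 7 buffer/MeOH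
Reagents that add atoms: none
Why: Evans boron glycolate aldol, in which the Z-boron enolate reacts through a Zimmerman–Traxler chair on the face away from the auxiliary benzyl group and should set the 2,3-syn (2R,3S) pair that becomes C3 and C2 of the upper and lower units.

**Step 2**
Reactants: 4 (S)-4-benzyl-3-[(benzyloxy)acetyl]oxazolidin-2-one; 2 4-(benzyloxy)benzaldehyde
Product: 5 (S)-4-benzyl-3-[(2S,3R)-2-(benzyloxy)-3-[4-(benzyloxy)phenyl]-3-hydroxypropanoyl]oxazolidin-2-one
Conditions: Bu2BOTf, Et3N, CH2Cl2, −78 → 0 °C; 2, −78 → 0 °C; H2O2, pH 7 buffer/MeOH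
Reagents that add atoms: none
Why: the same Evans glycolate aldol with the enantiomeric auxiliary should give the (2S,3R) syn pair for C3 and C2 of the middle unit.

**Step 3**
Reactants: 3 syn-aldol imide
Product: 6 (2R,3S)-2-(benzyloxy)-3-[4-(benzyloxy)phenyl]-3-hydroxy-N-methoxy-N-methylpropanamide
Conditions: MeNH(OMe)·HCl, AlMe3, CH2Cl2, −10 → 0 °C; aq. HCl
Reagents that add atoms: N,O-dimethylhydroxylamine hydrochloride, CNOC.Cl
Why: AlMe3-mediated transamination of a β-hydroxy N-acyloxazolidinone to the Weinreb amide, helped by the free β-hydroxyl; no stereocentre is touched.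

**Step 4**
Reactants: 5 syn-aldol imide (enantiomeric series)
Product: 7 (2S,3R)-2-(benzyloxy)-3-[4-(benzyloxy)phenyl]-3-hydroxy-N-methoxy-N-methylpropanamide
Conditions: MeNH(OMe)·HCl, AlMe3, CH2Cl2, −10 → 0 °C; aq. HCl
Reagents that add atoms: N,O-dimethylhydroxylamine hydrochloride, CNOC.Cl
Why: the same AlMe3-mediated Weinreb transamination; no stereocentre is touched.

**Step 5**
Reactants: 3 syn-aldol imide
Product: 8 (1S,2S)-2-(benzyloxy)-1-[4-(benzyloxy)phenyl]propane-1,3-diol
Conditions: LiBH4, MeOH (1 equiv), THF, 0 °C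
Reagents that add atoms: none
Why: reductive removal of the oxazolidinone with LiBH4 gives the 1,3-diol without touching either stereocentre.

**Step 6**
Reactants: 8 diol
Product: 9 (1S,2S)-2-(benzyloxy)-1-[4-(benzyloxy)phenyl]-3-[(tert-butyldiphenylsilyl)oxy]propan-1-ol
Conditions: TBDPSCl, imidazole, CH2Cl2, 0 °C
Reagents that add atoms: tert-butyl(chloro)diphenylsilane, CC(C)(C)[Si](Cl)(c1ccccc1)c1ccccc1
Why: silylation with the bulky chlorosilane is selective for the primary over the secondary benzylic hydroxyl.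

**Step 7**
Reactants: 10 1,3-bis(benzyloxy)-5-bromobenzene
Product: 11 1,5-bis(benzyloxy)-2,3-dibromobenzene
Conditions: NBS, MeCN, 0 °C → rt
Reagents that add atoms: N-bromosuccinimide, O=C1CCC(=O)N1Br
Why: electrophilic aromatic bromination of a 5-substituted resorcinol diether goes para to one alkoxy group and ortho to the other (next to the bromine) and not between the two alkoxy groups.

**Step 8**
Reactants: 6 hydroxy Weinreb amide; 10 1,3-bis(benzyloxy)-5-bromobenzene
Product: 12 (2R,3S)-2-(benzyloxy)-3-[4-(benzyloxy)phenyl]-3-[3,5-bis(benzyloxy)phenoxy]-N-methoxy-N-methylpropanamide (upper-unit fragment)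
Conditions: [Pd(allyl)Cl]2 (2 mol%), RockPhos (6 mol%), Cs2CO3, toluene, 80 °C
Reagents that add atoms: none
Why: Pd-catalysed C–O cross-coupling of a secondary alcohol with an aryl bromide (Buchwald etherification) forms the aryl–O bond, so the carbinol carbon (future C2) keeps its configuration.

**Step 9**
Reactants: 7 hydroxy Weinreb amide (enantiomeric series); 11 dibromide
Product: 13 (2S,3R)-2-(benzyloxy)-3-[4-(benzyloxy)phenyl]-3-[3,5-bis(benzyloxy)-2-bromophenoxy]-N-methoxy-N-methylpropanamide (middle-unit fragment)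
Conditions: [Pd(allyl)Cl]2 (2 mol%), RockPhos (6 mol%), Cs2CO3, toluene, 80 °C
Reagents that add atoms: none
Why: the same Pd-catalysed etherification with retention at carbon; oxidative addition should select the C3–Br of 11 (meta to both benzyloxy groups, one ortho hydrogen) over the C2–Br (ortho and para to the donors, flanked by Br and OBn).

**Step 10**
Reactants: 9 silyl ether alcohol; 11 dibromide
Product: 14 tert-butyl{(2S,3S)-2-(benzyloxy)-3-[4-(benzyloxy)phenyl]-3-[3,5-bis(benzyloxy)-2-bromophenoxy]propoxy}diphenylsilane (lower-unit fragment)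
Conditions: [Pd(allyl)Cl]2 (2 mol%), RockPhos (6 mol%), Cs2CO3, toluene, 80 °C
Reagents that add atoms: none
Why: the same chemoselective Pd-catalysed etherification with retention at the carbinol carbon; the weak carbonate base should not trigger silyl migration.

**Step 11**
Reactants: 14 lower-unit aryl bromide; 13 middle-unit Weinreb amide
Product: 16 seco-dimer aryl ketone (ring G of 14 acylated at the former C–Br by the (2S,3R)-propanoyl chain of 13), via aryllithium 15 (not isolated)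
Conditions: t-BuLi (2 equiv), Et2O, −78 °C; then 13, THF, −78 → −40 °C
Reagents that add atoms: none
Why: bromine–lithium exchange followed by Weinreb ketone synthesis, where the chelated tetrahedral intermediate stops over-addition and the low temperature keeps exchange with the aryl bromide of 13 and enolisation slow.

**Step 12**
Reactants: 16 seco-dimer aryl ketone
Product: 18 8-bromo seco-dimer with the middle pyran ring closed (2,3-cis-3,4-cis), via flavan-4-ylium cation 17 (not isolated)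
Conditions: Et3SiH (5 equiv), TMSOTf (0.5 equiv), CH2Cl2, −78 → 0 °C
Reagents that add atoms: none
Why: Proposed new method: the silyl-triflate-activated ketone is attacked 6-exo-trig by the free ortho carbon of ring D, the tertiary silyl ether ionises to cation 17 (stabilised by rings D and G), and Et3SiH adds anti to the axial 3-benzyloxy group to set C4 cis to O3 and to the 2-aryl group; the closest known reaction type is the acid/silane reductive Friedel–Crafts alkylation of electron-rich arenes by ketones, together with the silane reduction of aryl-stabilised cyclic cations used for C-aryl glycosides.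

**Step 13**
Reactants: 18 8-bromo seco-dimer; 12 upper-unit Weinreb amide
Product: 20 seco-trimer aryl ketone (C8 of ring D acylated by the (2R,3S)-propanoyl chain of 12), via aryllithium 19 (not isolated)
Conditions: t-BuLi (2 equiv), Et2O, −78 °C; then 12, THF, −78 → −40 °C
Reagents that add atoms: none
Why: bromine–lithium exchange at C8 of a 5,7-dibenzyloxyflavan followed by Weinreb ketone synthesis; no other aryl halide is present and no stereocentre is touched.

**Step 14**
Reactants: 20 seco-trimer aryl ketone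
Product: 22 seco-trimer with upper and middle pyran rings closed (both 2,3-cis-3,4-cis; lower chain still open as the TBDPS ether), via flavan-4-ylium cation 21 (not isolated)
Conditions: Et3SiH (5 equiv), TMSOTf (0.5 equiv), CH2Cl2, −78 → 0 °C
Reagents that add atoms: none
Why: Proposed new method: the silyl triflate activates the C4 ketone carried by C8 of ring D, C4a of ring A (ortho to O1 and to the 5-benzyloxy group, para to the 7-benzyloxy group) attacks it in a Friedel–Crafts hydroxyalkylation, the tertiary silyl ether ionises to the C4 cation 21 stabilised by rings A and D, and Et3SiH reduces 21. The closest known reaction type is the acid/silane reductive Friedel–Crafts alkylation of electron-rich arenes by ketones, combined with the stereoselective Et3SiH reduction of aryl-substituted cyclic cations in C-aryl glycoside synthesis; it has not been shown for β-aryloxy α-alkoxy ketones giving 4-arylflavans. The pyran ring (O1–C2–C3–C4–C4a–C8a) closes by a Baldwin-allowed 6-exo-trig attack of the arene on the carbonyl carbon, and only the two equivalent ortho carbons of ring A can reach C4. The new stereocentre C4 is controlled by the half-chair of 21, in which the 2-aryl group is equatorial and the 3-benzyloxy group axial (A(1,2) strain with the C4 aryl group), so hydride enters axially on the face anti to C3–O and leaves H4 trans and the ring-D aryl group cis to O3 (2,3-cis-3,4-cis). The step needs cyclisation to beat direct silane reduction of the ketone, and hydride capture to beat loss of H3 from 21; the hindered 2,6-dioxygenated aryl ketone accepts external hydride slowly while the tethered trialkoxyarene has a high effective molarity, and excess silane at low temperature traps 21.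

**Step 15**
Reactants: 22 seco-trimer TBDPS ether
Product: 23 seco-trimer primary alcohol
Conditions: TBAF, AcOH, THF, rt
Reagents that add atoms: none
Why: buffered fluoride cleavage of the primary silyl ether leaves benzyl ethers and all stereocentres untouched.

**Step 16**
Reactants: 23 seco-trimer primary alcohol
Product: 24 seco-trimer α-benzyloxy aldehyde
Conditions: Dess–Martin periodinane, CH2Cl2, 0 °C → rt
Reagents that add atoms: none
Why: Dess–Martin oxidation under non-basic conditions gives the aldehyde without epimerising the adjacent C3; it is used at once.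

**Step 17**
Reactants: 24 seco-trimer aldehyde
Product: 25 dodeca-O-benzyl trimer with the lower pyran ring closed and a free 4-OH (lower unit 2,3-cis-3,4-trans)
Conditions: BF3·OEt2 (0.3 equiv), CH2Cl2, −78 °C; Et3N quench
Reagents that add atoms: none
Why: intramolecular Friedel–Crafts hydroxyalkylation in which C4a of ring G (ortho to O1 and O5, para to O7) attacks the BF3-bound aldehyde through a half-chair with the 2-aryl group equatorial, the 3-benzyloxy group axial and the C4–O bond axial (anti to the C3–O dipole and away from the peri 5-benzyloxy group), which should give the 3,4-trans 4-ol.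

**Step 18**
Reactants: 25 dodeca-O-benzyl trimer
Product: 26 target CNP0159291.1
Conditions: H2 (1 atm), Pd(OH)2/C, THF/MeOH, rt
Reagents that add atoms: none
Why: neutral hydrogenolysis of the twelve benzyl ethers over Pearlman's catalyst, stopped at the calculated hydrogen uptake to spare the benzylic C4–OH and C2–O1 bonds; no stereocentre is touched.

**Compound list**
1 | (R)-4-benzyl-3-[(benzyloxy)acetyl]oxazolidin-2-one | O=C1OC[C@@H](Cc2ccccc2)N1C(=O)COCc1ccccc1 | starting material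
2 | 4-(benzyloxy)benzaldehyde | O=Cc1ccc(OCc2ccccc2)cc1 | starting material
3 | (R)-4-benzyl-3-[(2R,3S)-2-(benzyloxy)-3-[4-(benzyloxy)phenyl]-3-hydroxypropanoyl]oxazolidin-2-one | O=C1OC[C@@H](Cc2ccccc2)N1C(=O)[C@H](OCc1ccccc1)[C@@H](O)c1ccc(OCc2ccccc2)cc1 | intermediate
4 | (S)-4-benzyl-3-[(benzyloxy)acetyl]oxazolidin-2-one | O=C1OC[C@H](Cc2ccccc2)N1C(=O)COCc1ccccc1 | starting material
5 | (S)-4-benzyl-3-[(2S,3R)-2-(benzyloxy)-3-[4-(benzyloxy)phenyl]-3-hydroxypropanoyl]oxazolidin-2-one | O=C1OC[C@H](Cc2ccccc2)N1C(=O)[C@@H](OCc1ccccc1)[C@H](O)c1ccc(OCc2ccccc2)cc1 | intermediate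
6 | (2R,3S)-2-(benzyloxy)-3-[4-(benzyloxy)phenyl]-3-hydroxy-N-methoxy-N-methylpropanamide | CON(C)C(=O)[C@H](OCc1ccccc1)[C@@H](O)c1ccc(OCc2ccccc2)cc1 | intermediate
7 | (2S,3R)-2-(benzyloxy)-3-[4-(benzyloxy)phenyl]-3-hydroxy-N-methoxy-N-methylpropanamide | CON(C)C(=O)[C@@H](OCc1ccccc1)[C@H](O)c1ccc(OCc2ccccc2)cc1 | intermediate
8 | (1S,2S)-2-(benzyloxy)-1-[4-(benzyloxy)phenyl]propane-1,3-diol | OC[C@H](OCc1ccccc1)[C@@H](O)c1ccc(OCc2ccccc2)cc1 | intermediate
9 | (1S,2S)-2-(benzyloxy)-1-[4-(benzyloxy)phenyl]-3-[(tert-butyldiphenylsilyl)oxy]propan-1-ol | CC(C)(C)[Si](c1ccccc1)(c1ccccc1)OC[C@H](OCc1ccccc1)[C@@H](O)c1ccc(OCc2ccccc2)cc1 | intermediate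
10 | 1,3-bis(benzyloxy)-5-bromobenzene | Brc1cc(OCc2ccccc2)cc(OCc2ccccc2)c1 | starting material
11 | 1,5-bis(benzyloxy)-2,3-dibromobenzene | Brc1cc(OCc2ccccc2)cc(OCc2ccccc2)c1Br | intermediate
12 | (2R,3S)-2-(benzyloxy)-3-[4-(benzyloxy)phenyl]-3-[3,5-bis(benzyloxy)phenoxy]-N-methoxy-N-methylpropanamide | CON(C)C(=O)[C@H](OCc1ccccc1)[C@H](c1ccc(OCc2ccccc2)cc1)Oc1cc(OCc2ccccc2)cc(OCc2ccccc2)c1 | intermediate
13 | (2S,3R)-2-(benzyloxy)-3-[4-(benzyloxy)phenyl]-3-[3,5-bis(benzyloxy)-2-bromophenoxy]-N-methoxy-N-methylpropanamide | CON(C)C(=O)[C@@H](OCc1ccccc1)[C@@H](c1ccc(OCc2ccccc2)cc1)Oc1cc(OCc2ccccc2)cc(OCc2ccccc2)c1Br | intermediate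
14 | tert-butyl{(2S,3S)-2-(benzyloxy)-3-[4-(benzyloxy)phenyl]-3-[3,5-bis(benzyloxy)-2-bromophenoxy]propoxy}diphenylsilane | CC(C)(C)[Si](c1ccccc1)(c1ccccc1)OC[C@H](OCc1ccccc1)[C@H](c1ccc(OCc2ccccc2)cc1)Oc1cc(OCc2ccccc2)cc(OCc2ccccc2)c1Br | intermediate
15 | aryllithium from 14 (Li in place of Br) | CC(C)(C)[Si](c1ccccc1)(c1ccccc1)OC[C@H](OCc1ccccc1)[C@H](c1ccc(OCc2ccccc2)cc1)Oc1cc(OCc2ccccc2)cc(OCc2ccccc2)c1[Li] | intermediate
16 | seco-dimer aryl ketone: 14 with Br replaced by the (2S,3R)-2-(benzyloxy)-3-[4-(benzyloxy)phenyl]-3-[3,5-bis(benzyloxy)-2-bromophenoxy]propanoyl group | CC(C)(C)[Si](c1ccccc1)(c1ccccc1)OC[C@H](OCc1ccccc1)[C@H](c1ccc(OCc2ccccc2)cc1)Oc1cc(OCc2ccccc2)cc(OCc2ccccc2)c1C(=O)[C@@H](OCc1ccccc1)[C@@H](c1ccc(OCc2ccccc2)cc1)Oc1cc(OCc2ccccc2)cc(OCc2ccccc2)c1Br | intermediate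
17 | middle-unit 4-aryl-8-bromoflavan-4-ylium triflate (C2 R, 3-OBn cis to the 2-aryl group; ring G aryl on C4) | c5ccccc5COc1ccc([C@H]2Oc3c(c(OCc5ccccc5)cc(OCc5ccccc5)c3Br)[C+](c3c(OCc5ccccc5)cc(OCc5ccccc5)cc3O[C@@H](c3ccc(OCc5ccccc5)cc3)[C@@H](OCc3ccccc3)CO[Si](c3ccccc3)(c3ccccc3)C(C)(C)C)[C@H]2OCc2ccccc2)cc1.[O-]S(=O)(=O)C(F)(F)F | intermediate
18 | 8-bromo seco-dimer: (2R,3R)-3,5,7-tris(benzyloxy)-2-[4-(benzyloxy)phenyl]-8-bromoflavan carrying at C4 (all-cis) the ring G aryl group with the open (2S,3S) lower chain as TBDPS ether | c5ccccc5COc1ccc([C@H]2Oc3c(c(OCc5ccccc5)cc(OCc5ccccc5)c3Br)[C@@H](c3c(OCc5ccccc5)cc(OCc5ccccc5)cc3O[C@@H](c3ccc(OCc5ccccc5)cc3)[C@@H](OCc3ccccc3)CO[Si](c3ccccc3)(c3ccccc3)C(C)(C)C)[C@H]2OCc2ccccc2)cc1 | intermediate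
19 | aryllithium from 18 (Li at C8 of ring D) | c5ccccc5COc1ccc([C@H]2Oc3c(c(OCc5ccccc5)cc(OCc5ccccc5)c3[Li])[C@@H](c3c(OCc5ccccc5)cc(OCc5ccccc5)cc3O[C@@H](c3ccc(OCc5ccccc5)cc3)[C@@H](OCc3ccccc3)CO[Si](c3ccccc3)(c3ccccc3)C(C)(C)C)[C@H]2OCc2ccccc2)cc1 | intermediate
20 | seco-trimer aryl ketone: 18 with Br replaced by the (2R,3S)-2-(benzyloxy)-3-[4-(benzyloxy)phenyl]-3-[3,5-bis(benzyloxy)phenoxy]propanoyl group | c5ccccc5COc1ccc([C@H]2Oc3c(c(OCc5ccccc5)cc(OCc5ccccc5)c3C(=O)[C@H](OCc5ccccc5)[C@H](c3ccc(OCc5ccccc5)cc3)Oc3cc(OCc5ccccc5)cc(OCc5ccccc5)c3)[C@@H](c3c(OCc5ccccc5)cc(OCc5ccccc5)cc3O[C@@H](c3ccc(OCc5ccccc5)cc3)[C@@H](OCc3ccccc3)CO[Si](c3ccccc3)(c3ccccc3)C(C)(C)C)[C@H]2OCc2ccccc2)cc1 | intermediate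
21 | upper-unit 4-arylflavan-4-ylium triflate (C2 S, 3-OBn cis to the 2-aryl group; C8 of ring D on C4) | c5ccccc5COc1ccc([C@H]2Oc3c(c(OCc5ccccc5)cc(OCc5ccccc5)c3[C+]3c4c(OCc5ccccc5)cc(OCc5ccccc5)cc4O[C@@H](c4ccc(OCc5ccccc5)cc4)[C@H]3OCc3ccccc3)[C@@H](c3c(OCc5ccccc5)cc(OCc5ccccc5)cc3O[C@@H](c3ccc(OCc5ccccc5)cc3)[C@@H](OCc3ccccc3)CO[Si](c3ccccc3)(c3ccccc3)C(C)(C)C)[C@H]2OCc2ccccc2)cc1.[O-]S(=O)(=O)C(F)(F)F | intermediate
22 | seco-trimer TBDPS ether: upper (2S,3S,4-all-cis) and middle (2R,3R,4-all-cis) flavan units closed and joined 4→8, lower chain open | c5ccccc5COc1ccc([C@H]2Oc3c(c(OCc5ccccc5)cc(OCc5ccccc5)c3[C@H]3c4c(OCc5ccccc5)cc(OCc5ccccc5)cc4O[C@@H](c4ccc(OCc5ccccc5)cc4)[C@H]3OCc3ccccc3)[C@@H](c3c(OCc5ccccc5)cc(OCc5ccccc5)cc3O[C@@H](c3ccc(OCc5ccccc5)cc3)[C@@H](OCc3ccccc3)CO[Si](c3ccccc3)(c3ccccc3)C(C)(C)C)[C@H]2OCc2ccccc2)cc1 | intermediate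
23 | seco-trimer primary alcohol (22 without the silyl group) | c5ccccc5COc1ccc([C@H]2Oc3c(c(OCc5ccccc5)cc(OCc5ccccc5)c3[C@H]3c4c(OCc5ccccc5)cc(OCc5ccccc5)cc4O[C@@H](c4ccc(OCc5ccccc5)cc4)[C@H]3OCc3ccccc3)[C@@H](c3c(OCc5ccccc5)cc(OCc5ccccc5)cc3O[C@@H](c3ccc(OCc5ccccc5)cc3)[C@@H](OCc3ccccc3)CO)[C@H]2OCc2ccccc2)cc1 | intermediate
24 | seco-trimer aldehyde (lower chain ends in CHO next to the benzyloxy-bearing C3) | c5ccccc5COc1ccc([C@H]2Oc3c(c(OCc5ccccc5)cc(OCc5ccccc5)c3[C@H]3c4c(OCc5ccccc5)cc(OCc5ccccc5)cc4O[C@@H](c4ccc(OCc5ccccc5)cc4)[C@H]3OCc3ccccc3)[C@@H](c3c(OCc5ccccc5)cc(OCc5ccccc5)cc3O[C@@H](c3ccc(OCc5ccccc5)cc3)[C@@H](OCc3ccccc3)C=O)[C@H]2OCc2ccccc2)cc1 | intermediate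
25 | dodeca-O-benzyl trimer: all phenols and the three 3-hydroxyls benzylated, lower-unit 4-OH free (lower unit 2S,3S,4R) | c5ccccc5COc1ccc([C@H]2Oc3c(c(OCc5ccccc5)cc(OCc5ccccc5)c3[C@H]3c4c(OCc5ccccc5)cc(OCc5ccccc5)cc4O[C@@H](c4ccc(OCc5ccccc5)cc4)[C@H]3OCc3ccccc3)[C@@H](c3c(OCc5ccccc5)cc(OCc5ccccc5)c4c3O[C@@H](c3ccc(OCc5ccccc5)cc3)[C@@H](OCc3ccccc3)[C@@H]4O)[C@H]2OCc2ccccc2)cc1 | intermediate
26 | CNP0159291.1: upper unit (2S,3S,4R), middle unit (2R,3R,4S), lower flavan-3,4-diol unit (2S,3S,4R), joined 4→8 twice | Oc1ccc([C@H]2Oc3c(c(O)cc(O)c3[C@H]3c4c(O)cc(O)cc4O[C@@H](c4ccc(O)cc4)[C@H]3O)[C@@H](c3c(O)cc(O)c4c3O[C@@H](c3ccc(O)cc3)[C@@H](O)[C@@H]4O)[C@H]2O)cc1 | target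

**Totals**
Total step count: 18. Longest linear sequence: 12 steps (1, 5, 6, 10, 11, 12, 13, 14, 15, 16, 17, 18).

**Steps most likely to fail**

Step 14 (key step, proposed new method). The ketone may be reduced by the silane before ring A attacks, the acyclic C2–O aryl ether may ionise under the silyl triflate, or cation 21 may lose H3 and so erode the C3 configuration. The fallback reverses the order of bond formation with known reactions; it sets out from 12 and 18 and comes back at 22. Amide 12 would be reduced (LiAlH4, THF, −78 °C) to (2R,3S)-2-(benzyloxy)-3-[4-(benzyloxy)phenyl]-3-[3,5-bis(benzyloxy)phenoxy]propanal F1. BF3·OEt2-catalysed intramolecular hydroxyalkylation, as in step 17, would close the ring to the 2,3-cis flavan-4-ol F2, and Dess–Martin oxidation would give the 2,3-cis flavan-4-one F3. Aryllithium 19, made from 18 and transmetallated with CeCl3 to suppress enolisation, would add to F3 to give the tertiary 4-arylflavan-4-ol F4 (C4 configuration of no consequence). Ionic hydrogenation (Et3SiH, CF3CO2H, CH2Cl2, −40 °C) would then pass through the same cation 21 to 22.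

Step 12 (proposed new method). The failure modes are the same as in step 14, with protodebromination of ring D as a further risk. The same known-chemistry sequence serves; it sets out from 13 and 14 and comes back at 18. Amide 13 would be reduced to (2S,3R)-2-(benzyloxy)-3-[4-(benzyloxy)phenyl]-3-[3,5-bis(benzyloxy)-2-bromophenoxy]propanal F5, cyclised with BF3·OEt2 to the 8-bromoflavan-4-ol F6 and oxidised to the 8-bromoflavan-4-one F7. The organocerium reagent made from aryllithium 15 and CeCl3 would add to F7 to give the tertiary carbinol F8, and Et3SiH/CF3CO2H would reduce it through cation 17 to 18.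

Step 11. Bromine–lithium exchange between aryllithium 15 and the aryl bromide of 13 may scramble the two rings, or the hindered aryllithium may deprotonate α to the amide and expel the aryloxide. The fallback replaces the acylation by a faster carbonyl addition followed by oxidation; it sets out from 13 and 14 and comes back at 16. Aldehyde F5, made from 13 as above, would be treated with 15 at −78 °C, where addition to an aldehyde outruns exchange, to give the secondary carbinol F9 as an epimer mixture at the new centre. Dess–Martin oxidation would then give ketone 16.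

**Further compounds**
F1 | step 14 | (2R,3S)-2-(benzyloxy)-3-[4-(benzyloxy)phenyl]-3-[3,5-bis(benzyloxy)phenoxy]propanal | O=C[C@H](OCc1ccccc1)[C@H](c1ccc(OCc2ccccc2)cc1)Oc1cc(OCc2ccccc2)cc(OCc2ccccc2)c1
F2 | step 14 | (2S,3S,4R)-3,5,7-tris(benzyloxy)-2-[4-(benzyloxy)phenyl]chroman-4-ol | O[C@@H]1c2c(OCc3ccccc3)cc(OCc3ccccc3)cc2O[C@@H](c2ccc(OCc3ccccc3)cc2)[C@H]1OCc1ccccc1
F3 | step 14 | 2,3-cis-3,5,7-tris(benzyloxy)-2-[4-(benzyloxy)phenyl]chroman-4-one (2S) | O=C1c2c(OCc3ccccc3)cc(OCc3ccccc3)cc2O[C@@H](c2ccc(OCc3ccccc3)cc2)[C@H]1OCc1ccccc1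
F4 | step 14 | tertiary carbinol: 22 with OH in place of H at C4 of the upper unit (C4 undefined) | c5ccccc5COc1ccc([C@H]2Oc3c(c(OCc5ccccc5)cc(OCc5ccccc5)c3C3(O)c4c(OCc5ccccc5)cc(OCc5ccccc5)cc4O[C@@H](c4ccc(OCc5ccccc5)cc4)[C@H]3OCc3ccccc3)[C@@H](c3c(OCc5ccccc5)cc(OCc5ccccc5)cc3O[C@@H](c3ccc(OCc5ccccc5)cc3)[C@@H](OCc3ccccc3)CO[Si](c3ccccc3)(c3ccccc3)C(C)(C)C)[C@H]2OCc2ccccc2)cc1
F5 | step 12 | (2S,3R)-2-(benzyloxy)-3-[4-(benzyloxy)phenyl]-3-[3,5-bis(benzyloxy)-2-bromophenoxy]propanal | O=C[C@@H](OCc1ccccc1)[C@@H](c1ccc(OCc2ccccc2)cc1)Oc1cc(OCc2ccccc2)cc(OCc2ccccc2)c1Br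
F6 | step 12 | (2R,3R,4S)-3,5,7-tris(benzyloxy)-2-[4-(benzyloxy)phenyl]-8-bromochroman-4-ol | O[C@H]1c2c(OCc3ccccc3)cc(OCc3ccccc3)c(Br)c2O[C@H](c2ccc(OCc3ccccc3)cc2)[C@@H]1OCc1ccccc1
F7 | step 12 | 2,3-cis-3,5,7-tris(benzyloxy)-2-[4-(benzyloxy)phenyl]-8-bromochroman-4-one (2R) | O=C1c2c(OCc3ccccc3)cc(OCc3ccccc3)c(Br)c2O[C@H](c2ccc(OCc3ccccc3)cc2)[C@@H]1OCc1ccccc1
F8 | step 12 | tertiary carbinol: 18 with OH in place of H at C4 of the middle unit (C4 undefined) | c5ccccc5COc1ccc([C@H]2Oc3c(c(OCc5ccccc5)cc(OCc5ccccc5)c3Br)C(O)(c3c(OCc5ccccc5)cc(OCc5ccccc5)cc3O[C@@H](c3ccc(OCc5ccccc5)cc3)[C@@H](OCc3ccccc3)CO[Si](c3ccccc3)(c3ccccc3)C(C)(C)C)[C@H]2OCc2ccccc2)cc1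
F9 | step 11 | secondary carbinol: 16 with CH(OH) in place of the ketone (carbinol centre undefined) | CC(C)(C)[Si](c1ccccc1)(c1ccccc1)OC[C@H](OCc1ccccc1)[C@H](c1ccc(OCc2ccccc2)cc1)Oc1cc(OCc2ccccc2)cc(OCc2ccccc2)c1C(O)[C@@H](OCc1ccccc1)[C@@H](c1ccc(OCc2ccccc2)cc1)Oc1cc(OCc2ccccc2)cc(OCc2ccccc2)c1Br
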